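## The problem

The target is a C17 chain ending in a phenyl ring that passes through one ring only, a 1,2-dioxolane made of O1, O2, C3, C4 and C5 (numbering: C1 carboxyl, C2 its methylene, C3–C5 ring carbons, C6–C17 side chain). C3 carries a methyl group and the acetic acid arm; C5 carries a methyl group and a chain with a methyl branch at C7 and an (E,E)-phenyldiene at C14–C17. There are three stereocentres: C3 and C5, both fully substituted and oxygen-bearing with their methyl groups cis on the ring, and the remote C7. None of them can be used to control another, because C3 and C5 each carry one methyl and one methylene substituent of nearly the same size; each centre therefore needs its own reagent control or must be bought. The O–O bond will not survive hydrides, organometallics, low-valent metals or catalytic hydrogenation, and because it sits β to the carboxyl group an ester enolate can open the ring. The phenyldiene will not survive fluorine, oxidants or hydrogenation, so it must come last. The feature that makes the key step possible is that O1 and O2 are both tertiary alkoxy oxygens, on C5 and C3, held 1,3 across the C4 methylene: the ring is the cyclic peroxide of a di-tertiary 1,3-diol. Joining O1 to O2 breaks no C–O bond, so both carbinol configurations can be built as ordinary tertiary alcohols and carried into the ring unchanged. The price is that the 3,5-dihydroxy ester is a latent δ-lactone and must be released only just before ring closure.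

## Retrosynthesis

**Acid and diene (30 ⇒ 28 ⇒ 26 + 27; 26 ⇒ 25 ⇒ 24).** The last cuts are the ester C–O bond and the C14=C15 double bond. Acid 30 comes from methyl ester 28, and 28 from aldehyde 26 and diethyl cinnamylphosphonate 27 by Horner–Wadsworth–Emmons olefination. The diene cannot pass through fluorination or hydrogenation, so C14 is carried as the acetate in 24 and unmasked through alcohol 25. The forward steps must be mild enough for a peroxide β to an ester.

**The O–O bond (24 ⇒ 22).** The ring is opened between the two oxygens to give diol ester 22. The neighbouring cuts are C3–O or C5–O; in the forward direction these would mean bonding a peroxide oxygen to a tertiary carbon through a cation, a radical or a strained-ring opening, each of which puts a configuration at risk. The O–O cut asks nothing of the carbons. Diol 22 is acyclic and its stereocentres are plain tertiary alcohols. The forward reaction must turn one hydroxyl into an electrophilic oxygen and close onto the other without fragmenting the molecule.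

**Releasing the diol ester late (22 ⇒ 21 ⇒ 20).** The C2–H bond of 22 is traced back to the C2–O bond of glycidic ester 21. A trans-epoxide across C2–C3 cannot be spanned by a δ-lactone, so the C5 hydroxyl can be freed (21 from silyl ether 20) before the ester becomes able to lactonise. The forward step is a reductive cleavage of the epoxide C–O bond next to the ester; the C3–O bond stays.

**C1 oxidation level and the chain (20 ⇒ 19 ⇒ 17 ⇒ 16 ⇒ 14 + 15).** Ester 20 comes from acid 19 and this from epoxy alcohol 17. The saturated C8–C14 chain of 17 is cut at C10–C11: hydrogenation of 16, which comes from cross-metathesis of the isopropylidene end of 14 with pent-4-en-1-yl acetate 15. Placing this after all organometallic and hydride steps lets the acetate enter unprotected.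

**C3 (14 ⇒ 13 ⇒ 10).** The C2–O and C3–O bonds of 14 come from Sharpless epoxidation of (E)-allylic alcohol 13, which sets C3 by reagent control. The C3–CH3 and C1–C2 bonds of 13 come from alkyne 10 by carboalumination and hydroxymethylation, which gives the trisubstituted alkene as one geometric isomer. A carbonyl olefination at C3 would give E/Z mixtures and so diastereomers after epoxidation.

**From C5 carbinol to alkyne (10 ⇒ 9 ⇒ 8 ⇒ 7).** The alkyne carbon C2 is added to aldehyde 9. The aldehyde comes from diol 7 through bis-silyl ether 8, whose primary silyl ether alone is oxidised. The tertiary silyl ether is needed because a free tertiary β-hydroxy aldehyde would undergo retro-aldol cleavage under the basic homologation.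

**C5 and the chiral pool (7 ⇒ 6 ⇒ 5 ⇒ 2 ⇒ 1).** Diol 7 comes from epoxy alcohol 6 by hydride delivery to C4, and 6 from allylic alcohol 5 by a first Sharpless epoxidation that sets C5. Alcohol 5 is made from alkyne 2 in the same way as 13 from 10, and 2 from (R)-citronellal 1, which supplies C7 and maps its aldehyde carbon onto C5. Adding a methyl nucleophile to a C5 carbonyl under guidance from C3 was set aside for the reason given above: methyl and methylene on the controlling carbon offer no usable bias.

## Roads not taken

**Alternative 1:** Both C–O bonds are cut at once, back to 1,4-dimethylcyclopenta-1,3-diene A1 and singlet oxygen. The forward key step is the [4+2] addition across the diene termini, giving the meso bicyclic peroxide A2.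
- Merits: one well-known step makes the ring and fixes the cis relation of the two methyl groups with complete relative control. In ring construction this road is shorter and more certain than the chosen plan.
- Weak points: A2 is meso, so the target's absolute configuration requires an enantioselective desymmetrisation of two identical termini. The two alkene carbons must be cut apart and then grown differently, one by a single carbon to the acid and one by eleven carbons including the C7 stereocentre, all with the thermally labile peroxide already present. A1 also equilibrates with its double-bond isomers.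
- Comparison: the chosen plan spends many more steps before the ring exists. What it sets against this is that the peroxide is made after all reductions and organometallic steps, and that each stereocentre is set by a reagent.

**Alternative 2:** The O–C5 bond is cut. The forward step is acid-catalysed attack of the C3 hydroperoxide of A3 on the tertiary carbon of its C5–C6 epoxide, with inversion, giving dioxolane A4 with a hydroxyl at C6.
- Merits: 5-exo opening of an epoxide by a hydroperoxide is known chemistry, and C5 is delivered stereospecifically from an epoxide that asymmetric epoxidation can supply.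
- Weak points: A3 needs a tertiary hydroperoxide of defined configuration at C3, for which no stereoretentive preparation from an alcohol exists. A4 carries an extra hydroxyl at C6 that must be removed next to the O–O bond, where radical and hydride deoxygenations are unsafe. Attack at C6 (6-endo) competes.
- Comparison: the ring-forming step is better precedented than in the chosen plan. The chosen plan sets against it that it needs no configured hydroperoxide and no deoxygenation after the ring is made.

**Alternative 3:** The C4–C5 and O–C3 bonds are cut. A silylperoxy carbenium ion generated at C5 from peroxyketal A5 is attacked by the methylene carbon of methyl 3-methylbut-3-enoate A6, and the resulting C3 cation is captured by the peroxide oxygen, giving dioxolane ester A7.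
- Merits: the most convergent of the four plans and by far the shortest; the annulation is a known reaction type that accepts 1,1-disubstituted alkenes.
- Weak points: C5 reacts as a planar cation, so its configuration relative to C7 is not controlled. The C3/C5 relationship depends on telling a methyl from a methylene group on each carbon. The expected outcome is a mixture of all four C3/C5 isomers to be separated at the end.
- Comparison: in step count this road is clearly better. The chosen plan has only stereocontrol to set against it, which for a single-enantiomer target is the deciding point.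

Key step: step 16

Assumption on stereochemistry: both Sharpless epoxidations are taken to follow the sense known for geraniol, which gives its (2S,3S)-epoxide with L-(+)-diethyl tartrate; D-(−)-diethyl tartrate is therefore expected to give the (2R,3R)-epoxides 6 and 14.

Assumption on materials: (R)-citronellal, the Bestmann–Ohira reagent, pent-4-en-1-yl acetate and diethyl cinnamylphosphonate are taken as commercial.

Step 1
Reactants: 1 (R)-citronellal
Product: 2 (4R)-4,8-dimethylnon-7-en-1-yne
Conditions: dimethyl (1-diazo-2-oxopropyl)phosphonate, K2CO3, MeOH, 0 °C to rt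
Reagents that add atoms: dimethyl (1-diazo-2-oxopropyl)phosphonate (Bestmann–Ohira reagent), CC(=O)C(=[N+]=[N-])P(=O)(OC)OC
Why: Ohira–Bestmann (Seyferth–Gilbert) homologation of an aldehyde to a terminal alkyne; the C7 stereocentre is β to the carbonyl and cannot epimerise, and the trisubstituted alkene is inert.

Step 2
Reactants: 2 (4R)-4,8-dimethylnon-7-en-1-yne
Product: 5 (2E,5R)-3,5,9-trimethyldeca-2,8-dien-1-ol, via alkenylalane 3 (not isolated), via lithium alanate 4 (not isolated)
Conditions: Me3Al, Cp2ZrCl2 (0.25 equiv), CH2Cl2, 0 °C to rt; n-BuLi, THF, −78 °C; (CH2O)n, −78 °C to rt; aq. HCl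
Reagents that add atoms: trimethylaluminium, C[Al](C)C; paraformaldehyde (as formaldehyde), C=O
Why: Negishi zirconium-catalysed carboalumination adds methyl and aluminium syn across the terminal alkyne with methyl on the inner carbon, and the alanate is hydroxymethylated with retention, so the (E)-trisubstituted allylic alcohol is expected as a single geometric isomer; the isolated trisubstituted alkene does not react.

Step 3
Reactants: 5 (2E,5R)-3,5,9-trimethyldeca-2,8-dien-1-ol
Product: 6 [(2R,3R)-3-[(2R)-2,6-dimethylhept-5-en-1-yl]-3-methyloxiran-2-yl]methanol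
Conditions: Ti(OiPr)4 (cat.), D-(−)-diethyl tartrate, t-BuOOH, 4 Å MS, CH2Cl2, −20 °C
Reagents that add atoms: tert-butyl hydroperoxide, CC(C)(C)OO
Why: Katsuki–Sharpless asymmetric epoxidation; the tartrate sets the C5 stereocentre (and C4, erased in step 4) by reagent control on a geraniol-type substrate, and only the allylic alkene reacts.

Step 4
Reactants: 6 [(2R,3R)-3-[(2R)-2,6-dimethylhept-5-en-1-yl]-3-methyloxiran-2-yl]methanol
Product: 7 (3R,5R)-3,5,9-trimethyldec-8-ene-1,3-diol
Conditions: NaAlH2(OCH2CH2OMe)2 (Red-Al), THF, 0 °C to rt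
Reagents that add atoms: none
Why: Hydride is delivered from the aluminium alkoxide to the epoxide carbon next to the carbinol (regioselective reduction of a 2,3-epoxy alcohol to a 1,3-diol); the C5–O bond is untouched, so the tertiary alcohol keeps the epoxide configuration.

Step 5
Reactants: 7 (3R,5R)-3,5,9-trimethyldec-8-ene-1,3-diol
Product: 8 (3R,5R)-3,5,9-trimethyl-1,3-bis(triethylsilyloxy)dec-8-ene
Conditions: Et3SiOTf, 2,6-lutidine, CH2Cl2, −78 to 0 °C
Reagents that add atoms: triethylsilyl trifluoromethanesulfonate, CC[Si](CC)(CC)OS(=O)(=O)C(F)(F)F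
Why: Silyl triflate with a hindered base silylates the tertiary as well as the primary hydroxyl; the tertiary silyl ether is there to block retro-aldol cleavage in steps 6 and 7.

Step 6
Reactants: 8 (3R,5R)-3,5,9-trimethyl-1,3-bis(triethylsilyloxy)dec-8-ene
Product: 9 (3R,5R)-3,5,9-trimethyl-3-(triethylsilyloxy)dec-8-enal
Conditions: (COCl)2, DMSO, CH2Cl2, −78 to −30 °C; Et3N, −78 °C to rt
Reagents that add atoms: none
Why: Swern oxidation applied directly to a primary triethylsilyl ether: the chlorosulfonium reagent exchanges the unhindered primary silyl group and oxidises that position to the aldehyde, while the tertiary silyl ether is too hindered to react.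

Step 7
Reactants: 9 (3R,5R)-3,5,9-trimethyl-3-(triethylsilyloxy)dec-8-enal
Product: 10 triethyl{[(4R,6R)-4,6,10-trimethylundec-9-en-1-yn-4-yl]oxy}silane
Conditions: dimethyl (1-diazo-2-oxopropyl)phosphonate, K2CO3, MeOH, 0 °C to rt
Reagents that add atoms: dimethyl (1-diazo-2-oxopropyl)phosphonate (Bestmann–Ohira reagent), CC(=O)C(=[N+]=[N-])P(=O)(OC)OC
Why: Ohira–Bestmann homologation as in step 1; with the β-oxygen silylated the aldehyde has no retro-aldol path, and the triethylsilyl ether is stable to K2CO3 in methanol.

Step 8
Reactants: 10 triethyl{[(4R,6R)-4,6,10-trimethylundec-9-en-1-yn-4-yl]oxy}silane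
Product: 13 (2E,5R,7R)-3,5,7,11-tetramethyl-5-(triethylsilyloxy)dodeca-2,10-dien-1-ol, via alkenylalane 11 (not isolated), via lithium alanate 12 (not isolated)
Conditions: Me3Al, Cp2ZrCl2 (0.25 equiv), CH2Cl2, 0 °C to rt; n-BuLi, THF, −78 °C; (CH2O)n, −78 °C to rt; aq. NH4Cl
Reagents that add atoms: trimethylaluminium, C[Al](C)C; paraformaldehyde (as formaldehyde), C=O
Why: Negishi carboalumination and hydroxymethylation as in step 2 install the C3 methyl group and C1 and fix the (E)-geometry on which the configuration of C3 will depend; silyl ethers are tolerated.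

Step 9
Reactants: 13 (2E,5R,7R)-3,5,7,11-tetramethyl-5-(triethylsilyloxy)dodeca-2,10-dien-1-ol
Product: 14 [(2R,3R)-3-methyl-3-[(2R,4R)-2,4,8-trimethyl-2-(triethylsilyloxy)non-7-en-1-yl]oxiran-2-yl]methanol
Conditions: Ti(OiPr)4 (cat.), D-(−)-diethyl tartrate, t-BuOOH, 4 Å MS, CH2Cl2, −20 °C
Reagents that add atoms: tert-butyl hydroperoxide, CC(C)(C)OO
Why: Second Katsuki–Sharpless epoxidation; the same tartrate sets C3 (and C2, erased in step 15) by reagent control, which places the C3 and C5 methyl groups in the relation that becomes cis on the ring; the remote alkene is untouched.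

Step 10
Reactants: 14 [(2R,3R)-3-methyl-3-[(2R,4R)-2,4,8-trimethyl-2-(triethylsilyloxy)non-7-en-1-yl]oxiran-2-yl]methanol; 15 pent-4-en-1-yl acetate
Product: 16 (4E,8R,10R)-11-[(2R,3R)-3-(hydroxymethyl)-2-methyloxiran-2-yl]-8,10-dimethyl-10-(triethylsilyloxy)undec-4-en-1-yl acetate (E/Z mixture expected)
Conditions: second-generation Hoveyda–Grubbs catalyst, RuCl2(=CH-2-iPrOC6H4)(H2IMes) (5 mol%), 15 (4 equiv), CH2Cl2, 40 °C
Reagents that add atoms: none
Why: Olefin cross-metathesis in which the isopropylidene terminus exchanges for the terminal alkene of 15 with loss of isobutene; free hydroxyl, epoxide and silyl ether are tolerated, and the alkene geometry is irrelevant because it is removed in step 11.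

Step 11
Reactants: 16 (4E,8R,10R)-11-[(2R,3R)-3-(hydroxymethyl)-2-methyloxiran-2-yl]-8,10-dimethyl-10-(triethylsilyloxy)undec-4-en-1-yl acetate
Product: 17 (8R,10R)-11-[(2R,3R)-3-(hydroxymethyl)-2-methyloxiran-2-yl]-8,10-dimethyl-10-(triethylsilyloxy)undecyl acetate
Conditions: H2 (1 atm), Pd/C, EtOAc, rt
Reagents that add atoms: none
Why: Catalytic hydrogenation of an unhindered disubstituted alkene; the trisubstituted aliphatic epoxide is neither allylic nor benzylic and should survive neutral conditions, and from here on the molecule holds no C=C bond that fluorine could attack.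

Step 12
Reactants: 17 (8R,10R)-11-[(2R,3R)-3-(hydroxymethyl)-2-methyloxiran-2-yl]-8,10-dimethyl-10-(triethylsilyloxy)undecyl acetate
Product: 19 (2S,3R)-3-[(2R,4R)-11-acetoxy-2,4-dimethyl-2-(triethylsilyloxy)undecyl]-3-methyloxirane-2-carboxylic acid, via epoxy aldehyde 18 (not isolated)
Conditions: TEMPO (cat.), PhI(OAc)2 (2.5 equiv), MeCN/pH 7 buffer, 0 °C to rt
Reagents that add atoms: water, O
Why: Nitroxyl-catalysed oxidation of a primary alcohol through the aldehyde hydrate to the acid, a standard route from 2,3-epoxy alcohols to glycidic acids that leaves epoxide, acetate and silyl ether alone; the acid is used crude.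

Step 13
Reactants: 19 (2S,3R)-3-[(2R,4R)-11-acetoxy-2,4-dimethyl-2-(triethylsilyloxy)undecyl]-3-methyloxirane-2-carboxylic acid
Product: 20 methyl (2S,3R)-3-[(2R,4R)-11-acetoxy-2,4-dimethyl-2-(triethylsilyloxy)undecyl]-3-methyloxirane-2-carboxylate
Conditions: Me3SiCHN2, PhMe/MeOH, 0 °C
Reagents that add atoms: (trimethylsilyl)diazomethane, C[Si](C)(C)C=[N+]=[N-]
Why: Methyl ester formation with (trimethylsilyl)diazomethane under near-neutral conditions, so the acid-sensitive glycidic acid is not exposed to an esterification catalyst.

Step 14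
Reactants: 20 methyl (2S,3R)-3-[(2R,4R)-11-acetoxy-2,4-dimethyl-2-(triethylsilyloxy)undecyl]-3-methyloxirane-2-carboxylate
Product: 21 methyl (2S,3R)-3-[(2R,4R)-11-acetoxy-2-hydroxy-2,4-dimethylundecyl]-3-methyloxirane-2-carboxylate
Conditions: Bu4NF, AcOH, THF, 0 °C to rt
Reagents that add atoms: none
Why: Buffered fluoride cleavage of the tertiary triethylsilyl ether; the freed C5 hydroxyl cannot lactonise because the ester and the C4 chain are trans on the epoxide, and acetic acid keeps acetate and epoxide safe.

Step 15
Reactants: 21 methyl (2S,3R)-3-[(2R,4R)-11-acetoxy-2-hydroxy-2,4-dimethylundecyl]-3-methyloxirane-2-carboxylate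
Product: 22 methyl (3R,5R,7R)-14-acetoxy-3,5-dihydroxy-3,5,7-trimethyltetradecanoate
Conditions: SmI2 (2.5 equiv), HMPA, Me2NCH2CH2OH, THF, 0 °C
Reagents that add atoms: none
Why: Divalent samarium transfers electrons to the ester carbonyl and the epoxide C–O bond next to it breaks (known reduction of α,β-epoxy esters to β-hydroxy esters); the C3–O bond is not involved, so C3 keeps the configuration set in step 9, and the diol ester is released under neutral conditions and taken directly into step 16.

Step 16
Reactants: 22 methyl (3R,5R,7R)-14-acetoxy-3,5-dihydroxy-3,5,7-trimethyltetradecanoate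
Product: 24 methyl 2-[(3R,5R)-5-[(2R)-9-acetoxy-2-methylnonyl]-3,5-dimethyl-1,2-dioxolan-3-yl]acetate, via tertiary hypofluorite 23 (not isolated)
Conditions: F2 (10% in N2, ca. 1.2 equiv), NaF, EtCN, −78 °C
Reagents that add atoms: none
Why: Proposed new method: F2 is expected to fluorinate one tertiary hydroxyl of 22 at oxygen, the way tert-alkyl hypofluorites are made from alcohols, giving hypofluorite 23 with HF taken up by NaF; in an O–F bond oxygen is the positive end, and such hypofluorites are known to deliver their alkoxy oxygen to nucleophiles. The other hydroxyl, four atoms away, then attacks that oxygen and fluoride leaves, an intramolecular SN2 displacement at oxygen that closes the 1,2-dioxolane in the 5-exo-tet mode; either hydroxyl may be fluorinated first, since both hypofluorites close to the same ring. The closest known reaction type is the coupling of fluoroxy compounds with fluoroalkoxides to perfluoroalkyl peroxides, which has not been shown for hydrocarbon alcohols or for ring closure. No stereocentre is formed: only O–H and O–F bonds break, so C3 and C5 keep the configurations from steps 3 and 9 and the methyl groups come out cis. The selectivity needed is chemoselectivity: closure must outrun β-scission or 1,2-alkyl shift of the hypofluorite, fluorination of the tertiary C7–H bond and lactonisation of the hydroxy ester. It is secured by low temperature and dilute fluorine, by the two fully substituted carbons that hold the oxygens close, by NaF and the nitrile solvent that keep HF from accumulating, and by the ester and acetate groups, which deactivate nearby C–H bonds.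

Step 17
Reactants: 24 methyl 2-[(3R,5R)-5-[(2R)-9-acetoxy-2-methylnonyl]-3,5-dimethyl-1,2-dioxolan-3-yl]acetate
Product: 25 methyl 2-[(3R,5R)-5-[(2R)-9-hydroxy-2-methylnonyl]-3,5-dimethyl-1,2-dioxolan-3-yl]acetate
Conditions: K2CO3 (0.2 equiv), MeOH, 0 °C
Reagents that add atoms: none
Why: Base-catalysed transesterification removes the primary acetate as methyl acetate; the methyl ester can only exchange with itself, and carbonate in cold methanol is too weak a base to enolise the ester and open the peroxide.

Step 18
Reactants: 25 methyl 2-[(3R,5R)-5-[(2R)-9-hydroxy-2-methylnonyl]-3,5-dimethyl-1,2-dioxolan-3-yl]acetate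
Product: 26 methyl 2-[(3R,5R)-3,5-dimethyl-5-[(2R)-2-methyl-9-oxononyl]-1,2-dioxolan-3-yl]acetate
Conditions: TEMPO (cat.), PhI(OAc)2 (1.2 equiv), CH2Cl2, rt
Reagents that add atoms: none
Why: Nitroxyl-catalysed oxidation of a primary alcohol to the aldehyde without water, so it stops at the aldehyde; the oxidant does not touch dialkyl peroxides.

Step 19
Reactants: 26 methyl 2-[(3R,5R)-3,5-dimethyl-5-[(2R)-2-methyl-9-oxononyl]-1,2-dioxolan-3-yl]acetate; 27 diethyl cinnamylphosphonate
Product: 28 methyl 2-[(3R,5R)-3,5-dimethyl-5-[(2R,9E,11E)-2-methyl-12-phenyldodeca-9,11-dien-1-yl]-1,2-dioxolan-3-yl]acetate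
Conditions: 27, LiN(SiMe3)2, THF, −78 °C; then 26, −78 °C to rt
Reagents that add atoms: none
Why: Horner–Wadsworth–Emmons olefination with an allylic phosphonate anion, which favours the (E)-alkene at the new C14=C15 bond and keeps the styrene geometry; the anion is preformed so no free amide base meets the ester, and it is too weak a base to enolise it.

Step 20
Reactants: 28 methyl 2-[(3R,5R)-3,5-dimethyl-5-[(2R,9E,11E)-2-methyl-12-phenyldodeca-9,11-dien-1-yl]-1,2-dioxolan-3-yl]acetate
Product: 30 2-[(3R,5R)-3,5-dimethyl-5-[(2R,9E,11E)-2-methyl-12-phenyldodeca-9,11-dien-1-yl]-1,2-dioxolan-3-yl]acetic acid, via lithium carboxylate 29 (not isolated)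
Conditions: LiOH, THF/MeOH/H2O, 0 °C to rt; then 1 M HCl to pH 3
Reagents that add atoms: lithium hydroxide, [Li+].[OH-]
Why: Saponification of a methyl ester by hydroxide attack at the carbonyl carbon; once the carboxylate has formed, the α-hydrogens are no longer acidic enough for ring opening, and no stereocentre is involved.

Compound list

1 | (R)-citronellal, (3R)-3,7-dimethyloct-6-enal | C[C@H](CCC=C(C)C)CC=O | starting material
2 | (4R)-4,8-dimethylnon-7-en-1-yne | C[C@H](CCC=C(C)C)CC#C | intermediate
3 | dimethyl[(1E,4R)-2,4,8-trimethylnona-1,7-dien-1-yl]alane | C[C@H](CCC=C(C)C)C/C(C)=C/[Al](C)C | intermediate (not isolated)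
4 | lithium butyl(dimethyl)[(1E,4R)-2,4,8-trimethylnona-1,7-dien-1-yl]alanate | C[C@H](CCC=C(C)C)C/C(C)=C/[Al-](C)(C)CCCC.[Li+] | intermediate (not isolated)
5 | (2E,5R)-3,5,9-trimethyldeca-2,8-dien-1-ol | C[C@H](CCC=C(C)C)C/C(C)=C/CO | intermediate
6 | [(2R,3R)-3-[(2R)-2,6-dimethylhept-5-en-1-yl]-3-methyloxiran-2-yl]methanol | C[C@H](CCC=C(C)C)C[C@@]1(C)O[C@@H]1CO | intermediate
7 | (3R,5R)-3,5,9-trimethyldec-8-ene-1,3-diol | C[C@H](CCC=C(C)C)C[C@](O)(C)CCO | intermediate
8 | (3R,5R)-3,5,9-trimethyl-1,3-bis(triethylsilyloxy)dec-8-ene | C[C@H](CCC=C(C)C)C[C@](O[Si](CC)(CC)CC)(C)CCO[Si](CC)(CC)CC | intermediate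
9 | (3R,5R)-3,5,9-trimethyl-3-(triethylsilyloxy)dec-8-enal | C[C@H](CCC=C(C)C)C[C@](O[Si](CC)(CC)CC)(C)CC=O | intermediate
10 | triethyl{[(4R,6R)-4,6,10-trimethylundec-9-en-1-yn-4-yl]oxy}silane | C[C@H](CCC=C(C)C)C[C@](O[Si](CC)(CC)CC)(C)CC#C | intermediate
11 | dimethyl[(1E,4R,6R)-2,4,6,10-tetramethyl-4-(triethylsilyloxy)undeca-1,9-dien-1-yl]alane | C[C@H](CCC=C(C)C)C[C@](O[Si](CC)(CC)CC)(C)C/C(C)=C/[Al](C)C | intermediate (not isolated)
12 | lithium butyl(dimethyl)[(1E,4R,6R)-2,4,6,10-tetramethyl-4-(triethylsilyloxy)undeca-1,9-dien-1-yl]alanate | C[C@H](CCC=C(C)C)C[C@](O[Si](CC)(CC)CC)(C)C/C(C)=C/[Al-](C)(C)CCCC.[Li+] | intermediate (not isolated)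
13 | (2E,5R,7R)-3,5,7,11-tetramethyl-5-(triethylsilyloxy)dodeca-2,10-dien-1-ol | C[C@H](CCC=C(C)C)C[C@](O[Si](CC)(CC)CC)(C)C/C(C)=C/CO | intermediate
14 | [(2R,3R)-3-methyl-3-[(2R,4R)-2,4,8-trimethyl-2-(triethylsilyloxy)non-7-en-1-yl]oxiran-2-yl]methanol | C[C@H](CCC=C(C)C)C[C@](O[Si](CC)(CC)CC)(C)C[C@@]1(C)O[C@@H]1CO | intermediate
15 | pent-4-en-1-yl acetate | C=CCCCOC(C)=O | starting material
16 | (4E,8R,10R)-11-[(2R,3R)-3-(hydroxymethyl)-2-methyloxiran-2-yl]-8,10-dimethyl-10-(triethylsilyloxy)undec-4-en-1-yl acetate (E isomer shown; E/Z mixture expected) | C[C@H](CC/C=C/CCCOC(C)=O)C[C@](O[Si](CC)(CC)CC)(C)C[C@@]1(C)O[C@@H]1CO | intermediate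
17 | (8R,10R)-11-[(2R,3R)-3-(hydroxymethyl)-2-methyloxiran-2-yl]-8,10-dimethyl-10-(triethylsilyloxy)undecyl acetate | C[C@H](CCCCCCCOC(C)=O)C[C@](O[Si](CC)(CC)CC)(C)C[C@@]1(C)O[C@@H]1CO | intermediate
18 | (8R,10R)-11-[(2R,3S)-3-formyl-2-methyloxiran-2-yl]-8,10-dimethyl-10-(triethylsilyloxy)undecyl acetate | C[C@H](CCCCCCCOC(C)=O)C[C@](O[Si](CC)(CC)CC)(C)C[C@@]1(C)O[C@@H]1C=O | intermediate (not isolated)
19 | (2S,3R)-3-[(2R,4R)-11-acetoxy-2,4-dimethyl-2-(triethylsilyloxy)undecyl]-3-methyloxirane-2-carboxylic acid | C[C@H](CCCCCCCOC(C)=O)C[C@](O[Si](CC)(CC)CC)(C)C[C@@]1(C)O[C@@H]1C(=O)O | intermediate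
20 | methyl (2S,3R)-3-[(2R,4R)-11-acetoxy-2,4-dimethyl-2-(triethylsilyloxy)undecyl]-3-methyloxirane-2-carboxylate | C[C@H](CCCCCCCOC(C)=O)C[C@](O[Si](CC)(CC)CC)(C)C[C@@]1(C)O[C@@H]1C(=O)OC | intermediate
21 | methyl (2S,3R)-3-[(2R,4R)-11-acetoxy-2-hydroxy-2,4-dimethylundecyl]-3-methyloxirane-2-carboxylate | C[C@H](CCCCCCCOC(C)=O)C[C@](O)(C)C[C@@]1(C)O[C@@H]1C(=O)OC | intermediate
22 | methyl (3R,5R,7R)-14-acetoxy-3,5-dihydroxy-3,5,7-trimethyltetradecanoate | C[C@H](CCCCCCCOC(C)=O)C[C@](O)(C)C[C@](C)(CC(=O)OC)O | intermediate
23 | methyl (3R,5R,7R)-14-acetoxy-5-(fluorooxy)-3-hydroxy-3,5,7-trimethyltetradecanoate (the C3 regioisomer closes to the same ring) | C[C@H](CCCCCCCOC(C)=O)C[C@](OF)(C)C[C@](C)(CC(=O)OC)O | intermediate (not isolated)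
24 | methyl 2-[(3R,5R)-5-[(2R)-9-acetoxy-2-methylnonyl]-3,5-dimethyl-1,2-dioxolan-3-yl]acetate | C[C@H](CCCCCCCOC(C)=O)C[C@]1(C)C[C@](C)(CC(=O)OC)OO1 | intermediate
25 | methyl 2-[(3R,5R)-5-[(2R)-9-hydroxy-2-methylnonyl]-3,5-dimethyl-1,2-dioxolan-3-yl]acetate | C[C@H](CCCCCCCO)C[C@]1(C)C[C@](C)(CC(=O)OC)OO1 | intermediate
26 | methyl 2-[(3R,5R)-3,5-dimethyl-5-[(2R)-2-methyl-9-oxononyl]-1,2-dioxolan-3-yl]acetate | C[C@H](CCCCCCC=O)C[C@]1(C)C[C@](C)(CC(=O)OC)OO1 | intermediate
27 | diethyl cinnamylphosphonate, diethyl [(2E)-3-phenylprop-2-en-1-yl]phosphonate | CCOP(=O)(C/C=C/c1ccccc1)OCC | starting material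
28 | methyl 2-[(3R,5R)-3,5-dimethyl-5-[(2R,9E,11E)-2-methyl-12-phenyldodeca-9,11-dien-1-yl]-1,2-dioxolan-3-yl]acetate | C[C@H](CCCCCC/C=C/C=C/c1ccccc1)C[C@]1(C)C[C@](C)(CC(=O)OC)OO1 | intermediate
29 | lithium 2-[(3R,5R)-3,5-dimethyl-5-[(2R,9E,11E)-2-methyl-12-phenyldodeca-9,11-dien-1-yl]-1,2-dioxolan-3-yl]acetate | C[C@H](CCCCCC/C=C/C=C/c1ccccc1)C[C@]1(C)C[C@](C)(CC(=O)[O-])OO1.[Li+] | intermediate (not isolated)
30 | 2-[(3R,5R)-3,5-dimethyl-5-[(2R,9E,11E)-2-methyl-12-phenyldodeca-9,11-dien-1-yl]-1,2-dioxolan-3-yl]acetic acid | C[C@H](CCCCCC/C=C/C=C/c1ccccc1)C[C@]1(C)C[C@](C)(CC(=O)O)OO1 | target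

Total step count: 20. Longest linear sequence: 20 steps from 1 (15 and 27 are commercial and enter in steps 10 and 19).

Least certain steps

Step 16 (the proposed new method). The most likely failures are:
- fragmentation of the tertiary hypofluorite by β-scission or alkyl shift before the second oxygen arrives;
- fluorination of the tertiary C7–H bond;
- acid-promoted lactonisation of the hydroxy ester by HF that escapes the NaF.

The first two are competing reactions of fluorine and of electron-poor oxygen that are known to be fast on hydrocarbon substrates. The fallback uses known chemistry and forms the ring through C–O bonds instead: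
- From alkyne 10, the carboalumination of step 8 is repeated (through 11 and 12), but alanate 12 is quenched with methyl chloroformate to give methyl (2E,5R,7R)-3,5,7,11-tetramethyl-5-(triethylsilyloxy)dodeca-2,10-dienoate F1.
- Cross-metathesis with 15 as in step 10 gives methyl (2E,5R,7R,10E)-14-acetoxy-3,5,7-trimethyl-5-(triethylsilyloxy)tetradeca-2,10-dienoate F2.
- Hydrogenation over RhCl(PPh3)3, which leaves the trisubstituted enoate alone, gives methyl (2E,5R,7R)-14-acetoxy-3,5,7-trimethyl-5-(triethylsilyloxy)tetradec-2-enoate F3.
- 50% H2O2 with catalytic H2SO4 in THF cleaves the silyl ether and exchanges the C5 oxygen for a hydroperoxy group through the tertiary cation, giving methyl (2E,7R)-14-acetoxy-5-hydroperoxy-3,5,7-trimethyltetradec-2-enoate F4.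
- Et2NH in CF3CH2OH closes the ring by intramolecular conjugate addition of the hydroperoxide to the enoate, returning to the route at 24.

The cost is that C5 passes through a cation and C3 is formed without control, so 24 would have to be separated from its C3 and C5 epimers by preparative chromatography.

Step 10. Cross-metathesis of a hindered trisubstituted alkene may stall, with homodimerisation of 15 and alkene migration by ruthenium hydrides taking over. Fallback from 14:
- Ozonolysis (O3, CH2Cl2/MeOH, −78 °C; PPh3) cuts the isopropylidene group to (4R,6R)-7-[(2R,3R)-3-(hydroxymethyl)-2-methyloxiran-2-yl]-4,6-dimethyl-6-(triethylsilyloxy)heptanal F5.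
- A Wittig reaction with the ylide from (4-acetoxybutyl)triphenylphosphonium bromide and NaN(SiMe3)2 (one extra equivalent for the free hydroxyl) gives the (Z)-isomer of 16, F6.
- F6 is hydrogenated as in step 11 and returns at 17.

Step 15. Electron transfer may go too far (loss of the β-oxygen to give the enoate, or attack on the acetate), and the amino alcohol may trigger retro-aldol cleavage or lactonisation of the product. Fallback from 21:
- Sodium phenylselenolate, made from (PhSe)2 and NaBH4 in EtOH with AcOH, opens the epoxide at C2 by SN2 attack next to the ester to give methyl (2R,3R,5R,7R)-14-acetoxy-3,5-dihydroxy-3,5,7-trimethyl-2-(phenylselanyl)tetradecanoate F7.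
- A second equivalent of selenolate removes the selenium, returning at 22.

This is a two-electron nucleophilic route to the same C2–O cleavage and again leaves the C3–O bond alone.

Step 19. The new C14=C15 bond may form with incomplete (E)-selectivity, and the phosphonate anion may act as a base on the ester and open the peroxide. Fallback from 26:
- The stabilised ylide (triphenylphosphoranylidene)acetaldehyde in toluene gives methyl 2-[(3R,5R)-3,5-dimethyl-5-[(2R,9E)-2-methyl-11-oxoundec-9-en-1-yl]-1,2-dioxolan-3-yl]acetate F8 without any added base.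
- A Horner–Wadsworth–Emmons reaction of F8 with diethyl benzylphosphonate and LiN(SiMe3)2 builds the second (E)-alkene and returns at 28.

Further compounds

F1 | step 16 | methyl (2E,5R,7R)-3,5,7,11-tetramethyl-5-(triethylsilyloxy)dodeca-2,10-dienoate | C[C@H](CCC=C(C)C)C[C@](O[Si](CC)(CC)CC)(C)C/C(C)=C/C(=O)OC
F2 | step 16 | methyl (2E,5R,7R,10E)-14-acetoxy-3,5,7-trimethyl-5-(triethylsilyloxy)tetradeca-2,10-dienoate | C[C@H](CC/C=C/CCCOC(C)=O)C[C@](O[Si](CC)(CC)CC)(C)C/C(C)=C/C(=O)OC
F3 | step 16 | methyl (2E,5R,7R)-14-acetoxy-3,5,7-trimethyl-5-(triethylsilyloxy)tetradec-2-enoate | C[C@H](CCCCCCCOC(C)=O)C[C@](O[Si](CC)(CC)CC)(C)C/C(C)=C/C(=O)OC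
F4 | step 16 | methyl (2E,7R)-14-acetoxy-5-hydroperoxy-3,5,7-trimethyltetradec-2-enoate (both C5 epimers) | C[C@H](CCCCCCCOC(C)=O)CC(C)(OO)C/C(C)=C/C(=O)OC
F5 | step 10 | (4R,6R)-7-[(2R,3R)-3-(hydroxymethyl)-2-methyloxiran-2-yl]-4,6-dimethyl-6-(triethylsilyloxy)heptanal | C[C@H](CCC=O)C[C@](O[Si](CC)(CC)CC)(C)C[C@@]1(C)O[C@@H]1CO
F6 | step 10 | (4Z,8R,10R)-11-[(2R,3R)-3-(hydroxymethyl)-2-methyloxiran-2-yl]-8,10-dimethyl-10-(triethylsilyloxy)undec-4-en-1-yl acetate | C[C@H](CC/C=C\CCCOC(C)=O)C[C@](O[Si](CC)(CC)CC)(C)C[C@@]1(C)O[C@@H]1CO
F7 | step 15 | methyl (2R,3R,5R,7R)-14-acetoxy-3,5-dihydroxy-3,5,7-trimethyl-2-(phenylselanyl)tetradecanoate | C[C@H](CCCCCCCOC(C)=O)C[C@](O)(C)C[C@@](C)(O)[C@@H]([Se]c1ccccc1)C(=O)OC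
F8 | step 19 | methyl 2-[(3R,5R)-3,5-dimethyl-5-[(2R,9E)-2-methyl-11-oxoundec-9-en-1-yl]-1,2-dioxolan-3-yl]acetate | C[C@H](CCCCCC/C=C/C=O)C[C@]1(C)C[C@](C)(CC(=O)OC)OO1
A1 | alternative 1 | 1,4-dimethylcyclopenta-1,3-diene | CC1=CC=C(C)C1
A2 | alternative 1 | meso-1,4-dimethyl-2,3-dioxabicyclo[2.2.1]hept-5-ene | C[C@@]12C=C[C@@](C)(C1)OO2
A3 | alternative 2 | 4-[3-[9-(tert-butyldiphenylsilyloxy)nonan-2-yl]-2-methyloxiran-2-yl]-3-hydroperoxy-3-methylbutyl 2,2-dimethylpropanoate (configuration as in the SMILES) | C[C@H](CCCCCCCO[Si](c1ccccc1)(c1ccccc1)C(C)(C)C)[C@H]1O[C@]1(C)C[C@](C)(CCOC(=O)C(C)(C)C)OO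
A4 | alternative 2 | 1,2-dioxolane with a C6 hydroxyl, pivalate on the C1 arm and silyl ether at C14 (configuration as in the SMILES) | C[C@H](CCCCCCCO[Si](c1ccccc1)(c1ccccc1)C(C)(C)C)[C@@H](O)[C@]1(C)C[C@](C)(CCOC(=O)C(C)(C)C)OO1
A5 | alternative 3 | tert-butyl{[(8R)-10-methoxy-8-methyl-10-(triethylsilylperoxy)undecyl]oxy}diphenylsilane | C[C@H](CCCCCCCO[Si](c1ccccc1)(c1ccccc1)C(C)(C)C)CC(C)(OC)OO[Si](CC)(CC)CC
A6 | alternative 3 | methyl 3-methylbut-3-enoate | C=C(C)CC(=O)OC
A7 | alternative 3 | methyl 2-[(3R,5R)-5-[(2R)-9-(tert-butyldiphenylsilyloxy)-2-methylnonyl]-3,5-dimethyl-1,2-dioxolan-3-yl]acetate | C[C@H](CCCCCCCO[Si](c1ccccc1)(c1ccccc1)C(C)(C)C)C[C@]1(C)C[C@](C)(CC(=O)OC)OO1
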